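**Retrosynthetic overview**
- The vinylogous ester C–O bond is cut last: atromentin (mono-O-acylation at one acidic quinone OH) plus (2Z,4S,5S)-4,5-epoxyhex-2-enoic acid.
- The central quinone ring comes from a thermal 4π ring opening / 6π electrocyclization of a 4-alkenyl-4-hydroxycyclobutenone, followed by oxidation and hydrolysis.
- The cyclobutenone comes from dimethyl squarate, an aryllithium and a 1-aryl-2-methoxyvinyllithium.
- The epoxy acid comes from 3,4-di-O-acetyl-L-rhamnal: oxidation to the enelactone (Z-alkene locked in the ring, both stereocentres from L-rhamnose), then lactone opening with SN2 epoxide closure and inversion at C4.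
- Ring order: cyclobutene (bought) → central six-membered ring; pyranose → δ-enelactone → oxirane; the two halves are joined last.

Assumption: the two TBS-protected aryl building blocks, dimethyl squarate and 3,4-di-O-acetyl-L-rhamnal are taken as commercial; the racemic cyclobutenone and cyclohexadienone intermediates lose their stereocentres on aromatisation.

Abbreviation: TBSO = tert-butyldimethylsilyloxy.

**Step 1**
Reactants: 1 (4-bromophenoxy)(tert-butyl)dimethylsilane; 2 dimethyl squarate (3,4-dimethoxycyclobut-3-ene-1,2-dione)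
Product: 6 3-[4-(TBSO)phenyl]-4-methoxycyclobut-3-ene-1,2-dione, via aryllithium 3 (not isolated), via lithium alkoxide adduct 4 (not isolated), via trifluoroacetate 5 (not isolated)
Conditions: 1, n-BuLi, THF, −78 °C; cannulate into 2, THF, −78 °C; TFAA, −78 °C; aq NH4Cl
Reagents that add atoms: water (aqueous work-up), O
Why: Br/Li exchange and a single 1,2-addition of the aryllithium to a squarate carbonyl, then trifluoroacetylation of the tertiary alkoxide and hydrolytic allylic transposition with loss of methanol, give the 3-aryl-4-alkoxycyclobutenedione (squarate addition/rearrangement); no stereocentre.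

**Step 2**
Reactants: 7 4-(TBSO)benzaldehyde
Product: 8 tert-butyl[4-(2-methoxyethenyl)phenoxy]dimethylsilane (E/Z mixture)
Conditions: MeOCH2PPh3Cl, NaHMDS, THF, 0 °C → rt
Reagents that add atoms: (methoxymethyl)triphenylphosphonium chloride, COC[P+](c1ccccc1)(c1ccccc1)c1ccccc1.[Cl-]
Why: Wittig olefination with the methoxymethylene ylide gives the enol ether; the E/Z ratio is irrelevant because the geometry is reset in step 3.

**Step 3**
Reactants: 8 tert-butyl[4-(2-methoxyethenyl)phenoxy]dimethylsilane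
Product: 10 {4-[(Z)-1-bromo-2-methoxyethenyl]phenoxy}(tert-butyl)dimethylsilane, via dibromide 9 (not isolated)
Conditions: Br2, CH2Cl2, −78 °C; then DBU, −78 °C → rt
Reagents that add atoms: bromine, BrBr
Why: Bromination of the enol ether gives the α-bromo ether, and base-induced dehydrobromination (ionisation of the α-bromo ether, loss of the benzylic H) gives the β-bromo enol ether with aryl trans to OMe, i.e. Br cis to OMe.

**Step 4**
Reactants: 10 {4-[(Z)-1-bromo-2-methoxyethenyl]phenoxy}(tert-butyl)dimethylsilane; 6 3-[4-(TBSO)phenyl]-4-methoxycyclobut-3-ene-1,2-dione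
Product: 12 4-hydroxy-3-methoxy-2-[4-(TBSO)phenyl]-4-{(Z)-2-methoxy-1-[4-(TBSO)phenyl]ethenyl}cyclobut-2-en-1-one (racemic), via vinyllithium 11 (not isolated)
Conditions: 10, t-BuLi (2 equiv), THF, −78 °C; then 6, −78 °C; aq NH4Cl
Reagents that add atoms: none
Why: Br/Li exchange with retention gives the chelated vinyllithium (Li cis to OMe), which adds 1,2 to the more electrophilic, non-vinylogous-ester carbonyl of 6 (the one next to C–OMe); the carbinol centre is racemic and is destroyed in step 5.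

**Step 5**
Reactants: 12 4-hydroxy-3-methoxy-2-[4-(TBSO)phenyl]-4-{(Z)-2-methoxy-1-[4-(TBSO)phenyl]ethenyl}cyclobut-2-en-1-one
Product: 16 2,5-bis[4-(TBSO)phenyl]-3,6-dimethoxycyclohexa-2,5-diene-1,4-dione, via dienylketene 13 (not isolated), via cyclohexadienone 14 (not isolated), via hydroquinone 15 (not isolated)
Conditions: PhMe (degassed), 110 °C; then Ag2O, rt
Reagents that add atoms: none
Why: Thermal conrotatory 4π ring opening with the OH rotating outward gives the (Z)-dienylketene, whose 6π electrocyclization forms the central ring (Moore-type cyclobutenone rearrangement); tautomerisation to the hydroquinone and Ag2O oxidation give the quinone.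

**Step 6**
Reactants: 16 2,5-bis[4-(TBSO)phenyl]-3,6-dimethoxycyclohexa-2,5-diene-1,4-dione
Product: 17 atromentin (2,5-dihydroxy-3,6-bis(4-hydroxyphenyl)cyclohexa-2,5-diene-1,4-dione)
Conditions: NaOH (aq), 1,4-dioxane, 60 °C, Ar; then HCl (aq) to pH 2
Reagents that add atoms: sodium hydroxide, [Na+].[OH-]
Why: Addition–elimination hydrolysis of the two vinylogous methyl esters and hydroxide cleavage of the two aryl silyl ethers occur in one operation; acidification precipitates the free tetrol.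

**Step 7**
Reactants: 18 3,4-di-O-acetyl-L-rhamnal ((2S,3S,4S)-2-methyl-3,4-dihydro-2H-pyran-3,4-diyl diacetate)
Product: 20 (2S,3R)-2-methyl-6-oxo-3,6-dihydro-2H-pyran-3-yl acetate, via anomeric perester 19 (not isolated)
Conditions: mCPBA, BF3·OEt2, CH2Cl2, −20 °C
Reagents that add atoms: 3-chloroperoxybenzoic acid, OOC(=O)c1cccc(Cl)c1
Why: BF3-promoted Ferrier-type allylic displacement of the 3-acetate by the peracid gives the anomeric perester, which fragments to the α,β-unsaturated δ-lactone; the two L-rhamnose centres are untouched and the alkene is held cis by the ring.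

**Step 8**
Reactants: 20 (2S,3R)-2-methyl-6-oxo-3,6-dihydro-2H-pyran-3-yl acetate
Product: 21 (5R,6S)-5-hydroxy-6-methyl-5,6-dihydro-2H-pyran-2-one (osmundalactone)
Conditions: AcCl (0.3 equiv), MeOH, 0 °C → rt
Reagents that add atoms: none
Why: Acid-catalysed transesterification removes the acetate while the less electrophilic conjugated lactone survives, and the absence of base avoids translactonisation; both stereocentres are unchanged.

**Step 9**
Reactants: 21 (5R,6S)-5-hydroxy-6-methyl-5,6-dihydro-2H-pyran-2-one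
Product: 22 (2S,3R)-2-methyl-6-oxo-3,6-dihydro-2H-pyran-3-yl methanesulfonate
Conditions: MsCl, pyridine, CH2Cl2, 0 °C
Reagents that add atoms: methanesulfonyl chloride, CS(=O)(=O)Cl
Why: O-sulfonylation of the secondary alcohol proceeds with retention and turns the C4 oxygen of the future acid into a leaving group.

**Step 10**
Reactants: 22 (2S,3R)-2-methyl-6-oxo-3,6-dihydro-2H-pyran-3-yl methanesulfonate
Product: 24 (2Z)-3-[(2S,3S)-3-methyloxiran-2-yl]prop-2-enoic acid, via hydroxy mesylate carboxylate 23 (not isolated)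
Conditions: LiOH (2.1 equiv), THF/H2O, 0 °C; then cold aq H3PO4 to pH 3.5, extract, use at once
Reagents that add atoms: lithium hydroxide, [Li+].[OH-]
Why: Saponification opens the lactone to the (Z)-enoate and the released C5 alkoxide displaces the allylic mesylate by intramolecular SN2 (3-exo-tet) with inversion at C4, giving the trans (4S,5S) epoxide from the L-rhamnose centres with the Z geometry carried over from the ring.

**Step 11**
Reactants: 24 (2Z)-3-[(2S,3S)-3-methyloxiran-2-yl]prop-2-enoic acid; 17 atromentin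
Product: 26 4-hydroxy-2,5-bis(4-hydroxyphenyl)-3,6-dioxocyclohexa-1,4-dien-1-yl (2Z)-3-[(2S,3S)-3-methyloxiran-2-yl]prop-2-enoate, via acid chloride 25 (not isolated)
Conditions: 24, 1-chloro-N,N,2-trimethylprop-1-en-1-amine, CH2Cl2, 0 °C; then 17 (2 equiv), 2,6-lutidine (1 equiv), THF, −20 °C
Reagents that add atoms: none
Why: Ghosez's reagent forms the acid chloride under neutral conditions and 2,6-lutidine ionises only the vinylogous-acid OH of 17 (pKa about 3 against about 10 for the phenols), so O-acylation occurs at one quinone oxygen; excess symmetric 17 limits diacylation and the hindered base avoids Z→E isomerisation, leaving the stereocentres untouched.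

**Compound list**
1 | (4-bromophenoxy)(tert-butyl)dimethylsilane | CC(C)(C)[Si](C)(C)Oc1ccc(Br)cc1 | starting material
2 | dimethyl squarate (3,4-dimethoxycyclobut-3-ene-1,2-dione) | COC1=C(OC)C(=O)C1=O | starting material
3 | [4-(TBSO)phenyl]lithium (not isolated) | [Li]c1ccc(O[Si](C)(C)C(C)(C)C)cc1 | intermediate
4 | lithium 1-[4-(TBSO)phenyl]-2,3-dimethoxy-4-oxocyclobut-2-en-1-olate (racemic, not isolated) | [Li]OC1(c2ccc(O[Si](C)(C)C(C)(C)C)cc2)C(OC)=C(OC)C1=O | intermediate
5 | 1-[4-(TBSO)phenyl]-2,3-dimethoxy-4-oxocyclobut-2-en-1-yl trifluoroacetate (racemic, not isolated) | O=C(OC1(c2ccc(O[Si](C)(C)C(C)(C)C)cc2)C(OC)=C(OC)C1=O)C(F)(F)F | intermediate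
6 | 3-[4-(TBSO)phenyl]-4-methoxycyclobut-3-ene-1,2-dione | COC1=C(c2ccc(O[Si](C)(C)C(C)(C)C)cc2)C(=O)C1=O | intermediate
7 | 4-(TBSO)benzaldehyde | O=Cc1ccc(O[Si](C)(C)C(C)(C)C)cc1 | starting material
8 | tert-butyl[4-(2-methoxyethenyl)phenoxy]dimethylsilane (E/Z mixture) | COC=Cc1ccc(O[Si](C)(C)C(C)(C)C)cc1 | intermediate
9 | tert-butyl[4-(1,2-dibromo-2-methoxyethyl)phenoxy]dimethylsilane (diastereomer mixture, not isolated) | COC(Br)C(Br)c1ccc(O[Si](C)(C)C(C)(C)C)cc1 | intermediate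
10 | {4-[(Z)-1-bromo-2-methoxyethenyl]phenoxy}(tert-butyl)dimethylsilane (Br cis to OMe) | CO/C=C(\Br)c1ccc(O[Si](C)(C)C(C)(C)C)cc1 | intermediate
11 | {2-methoxy-1-[4-(TBSO)phenyl]ethenyl}lithium, Li cis to OMe (E by CIP, not isolated) | CO/C=C(\[Li])c1ccc(O[Si](C)(C)C(C)(C)C)cc1 | intermediate
12 | 4-hydroxy-3-methoxy-2-[4-(TBSO)phenyl]-4-{(Z)-2-methoxy-1-[4-(TBSO)phenyl]ethenyl}cyclobut-2-en-1-one (racemic) | CO/C=C(\C1(O)C(OC)=C(c2ccc(O[Si](C)(C)C(C)(C)C)cc2)C1=O)c1ccc(O[Si](C)(C)C(C)(C)C)cc1 | intermediate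
13 | (3Z,5Z)-4-hydroxy-3,6-dimethoxy-2,5-bis[4-(TBSO)phenyl]hexa-1,3,5-trien-1-one (dienylketene, not isolated) | O=C=C(c1ccc(O[Si](C)(C)C(C)(C)C)cc1)/C(OC)=C(O)\C(c1ccc(O[Si](C)(C)C(C)(C)C)cc1)=C/OC | intermediate
14 | 4-hydroxy-3,6-dimethoxy-2,5-bis[4-(TBSO)phenyl]cyclohexa-2,4-dien-1-one (racemic, not isolated) | COC1C(=O)C(c2ccc(O[Si](C)(C)C(C)(C)C)cc2)=C(OC)C(O)=C1c1ccc(O[Si](C)(C)C(C)(C)C)cc1 | intermediate
15 | 3,6-dimethoxy-2,5-bis[4-(TBSO)phenyl]benzene-1,4-diol (not isolated) | COc1c(O)c(-c2ccc(O[Si](C)(C)C(C)(C)C)cc2)c(OC)c(O)c1-c1ccc(O[Si](C)(C)C(C)(C)C)cc1 | intermediate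
16 | 2,5-bis[4-(TBSO)phenyl]-3,6-dimethoxycyclohexa-2,5-diene-1,4-dione | COC1=C(c2ccc(O[Si](C)(C)C(C)(C)C)cc2)C(=O)C(OC)=C(c2ccc(O[Si](C)(C)C(C)(C)C)cc2)C1=O | intermediate
17 | atromentin, 2,5-dihydroxy-3,6-bis(4-hydroxyphenyl)cyclohexa-2,5-diene-1,4-dione | OC1=C(c2ccc(O)cc2)C(=O)C(O)=C(c2ccc(O)cc2)C1=O | intermediate
18 | 3,4-di-O-acetyl-L-rhamnal, (2S,3S,4S)-2-methyl-3,4-dihydro-2H-pyran-3,4-diyl diacetate | C[C@@H]1OC=C[C@H](OC(C)=O)[C@H]1OC(C)=O | starting material
19 | 4-O-acetyl-2,3,6-trideoxy-L-erythro-hex-2-enopyranosyl 3-chloroperoxybenzoate (anomer mixture, not isolated) | C[C@@H]1OC(OOC(=O)c2cccc(Cl)c2)C=C[C@H]1OC(C)=O | intermediate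
20 | (2S,3R)-2-methyl-6-oxo-3,6-dihydro-2H-pyran-3-yl acetate | C[C@@H]1OC(=O)C=C[C@H]1OC(C)=O | intermediate
21 | (5R,6S)-5-hydroxy-6-methyl-5,6-dihydro-2H-pyran-2-one (osmundalactone) | C[C@@H]1OC(=O)C=C[C@H]1O | intermediate
22 | (2S,3R)-2-methyl-6-oxo-3,6-dihydro-2H-pyran-3-yl methanesulfonate | C[C@@H]1OC(=O)C=C[C@H]1OS(C)(=O)=O | intermediate
23 | lithium (2Z,4R,5S)-5-hydroxy-4-(methylsulfonyloxy)hex-2-enoate (not isolated) | C[C@H](O)[C@H](OS(C)(=O)=O)/C=C\C(=O)[O-].[Li+] | intermediate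
24 | (2Z)-3-[(2S,3S)-3-methyloxiran-2-yl]prop-2-enoic acid, i.e. (2Z,4S,5S)-4,5-epoxyhex-2-enoic acid | C[C@@H]1O[C@H]1/C=C\C(=O)O | intermediate
25 | (2Z)-3-[(2S,3S)-3-methyloxiran-2-yl]prop-2-enoyl chloride (not isolated) | C[C@@H]1O[C@H]1/C=C\C(Cl)=O | intermediate
26 | 4-hydroxy-2,5-bis(4-hydroxyphenyl)-3,6-dioxocyclohexa-1,4-dien-1-yl (2Z)-3-[(2S,3S)-3-methyloxiran-2-yl]prop-2-enoate | C[C@@H]1O[C@H]1/C=C\C(=O)OC1=C(c2ccc(O)cc2)C(=O)C(O)=C(c2ccc(O)cc2)C1=O | target

**Totals**
Total step count: 11. Longest linear sequence: 6 (steps 2, 3, 4, 5, 6, 11).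

**Three steps most likely to fail**

Step 4. The vinyllithium 11 loses LiOMe to give the arylalkyne if any E-bromide is present or if it isomerises, and the 1,2-addition must beat attack on the vinylogous ester. The fallback sets out from 6 and comes back at 15; it leaves the oxygen out of the nucleophile and adds it after the ring is built. Commercial 1-[4-(TBSO)phenyl]ethanone and 2,4,6-triisopropylbenzenesulfonohydrazide give N'-{1-[4-(TBSO)phenyl]ethylidene}-2,4,6-triisopropylbenzenesulfonohydrazide F1. n-BuLi (2 equiv, THF, −78 → 0 °C, Shapiro reaction) converts it into {1-[4-(TBSO)phenyl]ethenyl}lithium F2, which adds to 6 to give 4-hydroxy-3-methoxy-2-[4-(TBSO)phenyl]-4-{1-[4-(TBSO)phenyl]ethenyl}cyclobut-2-en-1-one F3. The same thermal 4π/6π cascade (PhMe, 110 °C) gives 3-methoxy-2,5-bis[4-(TBSO)phenyl]benzene-1,4-diol F4, and Ag2O gives 3-methoxy-2,5-bis[4-(TBSO)phenyl]cyclohexa-2,5-diene-1,4-dione F5. ZnCl2-promoted conjugate addition of methanol to the one free quinone position then gives hydroquinone 15, which is oxidised to 16 as in step 5.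

Step 8. Osmundalactone-type lactones can open or translactonise to the butenolide, so the acetate may not come off cleanly. The fallback sets out from 18 and comes back at 22; the protecting-group exchange is done on a glycoside before the lactone exists. Ferrier glycosylation (i-PrOH, cat. BF3·OEt2, CH2Cl2) gives isopropyl 4-O-acetyl-2,3,6-trideoxy-α-L-erythro-hex-2-enopyranoside F6. K2CO3/MeOH gives isopropyl 2,3,6-trideoxy-α-L-erythro-hex-2-enopyranoside F7, and MsCl/pyridine gives isopropyl 2,3,6-trideoxy-4-O-methylsulfonyl-α-L-erythro-hex-2-enopyranoside F8. BF3·OEt2/mCPBA then oxidises the anomeric acetal (same perester fragmentation as in step 7, with loss of isopropanol) to 22.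

Step 11. Diacylation, phenol acylation or acyl transfer from the labile vinylogous anhydride can erode the yield, and the epoxy acid chloride is sensitive. The fallback sets out from 16 and comes back at 26; the phenols stay masked during acylation. LiI (EtOAc, reflux, SN2 demethylation of the two vinylogous methyl esters, then acidification) gives 2,5-dihydroxy-3,6-bis[4-(TBSO)phenyl]cyclohexa-2,5-diene-1,4-dione F9. Acylation with 25 (1 equiv, 2,6-lutidine, THF, −20 °C) gives 4-hydroxy-3,6-dioxo-2,5-bis[4-(TBSO)phenyl]cyclohexa-1,4-dien-1-yl (2Z)-3-[(2S,3S)-3-methyloxiran-2-yl]prop-2-enoate F10. HF·pyridine buffered with pyridine (THF, 0 °C) removes the two aryl silyl ethers to give 26.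

**Further compounds**
F1 | step 4 | N'-{1-[4-(TBSO)phenyl]ethylidene}-2,4,6-triisopropylbenzenesulfonohydrazide | CC(=NNS(=O)(=O)c1c(C(C)C)cc(C(C)C)cc1C(C)C)c1ccc(O[Si](C)(C)C(C)(C)C)cc1
F2 | step 4 | {1-[4-(TBSO)phenyl]ethenyl}lithium | [Li]C(=C)c1ccc(O[Si](C)(C)C(C)(C)C)cc1
F3 | step 4 | 4-hydroxy-3-methoxy-2-[4-(TBSO)phenyl]-4-{1-[4-(TBSO)phenyl]ethenyl}cyclobut-2-en-1-one (racemic) | C=C(c1ccc(O[Si](C)(C)C(C)(C)C)cc1)C1(O)C(OC)=C(c2ccc(O[Si](C)(C)C(C)(C)C)cc2)C1=O
F4 | step 4 | 3-methoxy-2,5-bis[4-(TBSO)phenyl]benzene-1,4-diol | COc1c(O)c(-c2ccc(O[Si](C)(C)C(C)(C)C)cc2)cc(O)c1-c1ccc(O[Si](C)(C)C(C)(C)C)cc1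
F5 | step 4 | 3-methoxy-2,5-bis[4-(TBSO)phenyl]cyclohexa-2,5-diene-1,4-dione | COC1=C(c2ccc(O[Si](C)(C)C(C)(C)C)cc2)C(=O)C=C(c2ccc(O[Si](C)(C)C(C)(C)C)cc2)C1=O
F6 | step 8 | isopropyl 4-O-acetyl-2,3,6-trideoxy-α-L-erythro-hex-2-enopyranoside | C[C@@H]1O[C@@H](OC(C)C)C=C[C@H]1OC(C)=O
F7 | step 8 | isopropyl 2,3,6-trideoxy-α-L-erythro-hex-2-enopyranoside | C[C@@H]1O[C@@H](OC(C)C)C=C[C@H]1O
F8 | step 8 | isopropyl 2,3,6-trideoxy-4-O-methylsulfonyl-α-L-erythro-hex-2-enopyranoside | C[C@@H]1O[C@@H](OC(C)C)C=C[C@H]1OS(C)(=O)=O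
F9 | step 11 | 2,5-dihydroxy-3,6-bis[4-(TBSO)phenyl]cyclohexa-2,5-diene-1,4-dione | OC1=C(c2ccc(O[Si](C)(C)C(C)(C)C)cc2)C(=O)C(O)=C(c2ccc(O[Si](C)(C)C(C)(C)C)cc2)C1=O
F10 | step 11 | 4-hydroxy-3,6-dioxo-2,5-bis[4-(TBSO)phenyl]cyclohexa-1,4-dien-1-yl (2Z)-3-[(2S,3S)-3-methyloxiran-2-yl]prop-2-enoate | C[C@@H]1O[C@H]1/C=C\C(=O)OC1=C(c2ccc(O[Si](C)(C)C(C)(C)C)cc2)C(=O)C(O)=C(c2ccc(O[Si](C)(C)C(C)(C)C)cc2)C1=O
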